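**Dose first.** If initiator wears chains down as well as starting them, as a pseudo-first-order loss that follows the initiator charge, then late in a run the product of charge and time should count. That is our assumption, and larch is the run to read it from.

| flask | free monomer | initiator | temperature | remark | time |
|---|---|---|---|---|---|
| ash | 0.78 M | 28 mM | 5 °C | run made earlier |  |
| larch | 0.78 M | 62 mM | 20 °C | run made earlier |  |
| alder | 0.51 M | 25 mM | 5 °C | run made earlier |  |
| violet | 0.50 M | 50 mM | 20 °C |  | 3.0 d |
| green | 0.78 M | 25 mM | 20 °C |  | 3.0 d |

ash run (percent of the free monomer charged): time / d: monomer in chains / % = 0.333: 0.6; 0.625: 0.7; 1.25: 1.6; 2.00: 1.9; 4.00: 7.4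

larch run (percent of the free monomer charged): time / h: monomer in chains / % = 4.00: 0.5; 8.00: 4.1; 15.0: 13.1; 25.0: 25.3; 48.0: 34.4

alder run (percent of the free monomer charged): time / d: monomer in chains / % = 0.417: 0.5; 1.04: 0.6; 2.00: 1.6; 4.00: 5.9

(each reading ± 0.5 percentage points)

- which one finishes higher in amount of monomer in chains, in percent of the free monomer charged ("neither" within 2 percentage points) (violet / green / neither)
- amount of monomer in chains at the end, in percent of the free monomer charged, violet
- amount of monomer in chains at the end, in percent of the free monomer charged, green

- what was read earlier has a scatter of 0.5 percentage points, one standard deviation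

**Start-up.** Larch stands at 0.5 % after 4.00 h, so its start-up is shorter than the 3.0 d asked of the new flasks.

**The rise.** Larch then gains 12 percentage points in the 10.0 h up to 25.0 h, but 9.1 points in the next 23.0 h. Its rate of gain therefore falls to a third. We take 25.0 h as larch's bend, which is a reading with its scatter.

**The bend.** Green comes to 1.16 on our scale: the dose number Q, initiator charge times time, divided by the same product for larch at its bend. Violet comes to 2.32, and larch's last reading to 1.92. So green ends just past the bend, with less dose than larch's last reading, while violet goes further than larch was followed. Q says nothing of violet's smaller monomer charge. Our own reckoning therefore names no winner and gives no percentages.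

**The forecast.** It says green, with 2 % for violet and 30 % for green. Of violet it says that it “should barely polymerise, whatever its initiator level”.

**Result.** Green ends at 40.1 % and violet at 32.5 %, so green finishes higher.

    living end + monomer in chains → dead end (k = 2.20 × 10⁻⁵ /M/s, Ea = 58.0 kJ/mol)
    free monomer + initiator → living end + monomer in chains (k = 4.70 × 10⁻⁶ /M/s, Ea = 91.0 kJ/mol)
    free monomer + living end → monomer in chains + living end, rate k3*[living end]*[free monomer] (k = 5.40 × 10⁻⁴ /M/s, Ea = 72.0 kJ/mol)
    initiator + monomer in chains → initiator + over-reaction product (k = 1.80 × 10⁻⁴ /M/s, Ea = 81.0 kJ/mol)
    (constants at 20 °C)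

**Dose again.** Violet, at Q = 2.32, holds 36.8 % of the free monomer charged as over-reaction product, and green, at Q = 1.16, holds 15.3 %. A neighbour flask is like green but charged with 0.062 M of initiator, which gives it a higher Q than green, 2.88. After 3.0 d that neighbour holds less monomer in chains than green, at 29.7 %, and over-reaction product at 49.1 %.

(The runs were generated by integration for substances that don't exist, and the scatter is random.)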